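**Retrosynthetic overview**

1. The target comes from its di-tert-butyl ester 32 by acidolysis; 32 is cut at C12–C13 into the 9-vinyl decalin 24 and the (Z)-iodoenoate 30 (hydroboration, then B-alkyl Suzuki–Miyaura coupling).
2. 24 goes back to the 6-oxo-11-al decalin 20 (Wittig at C11, C6–C7 enol triflate, reduction); C5 and C9 are settled in 20 by enolization.
3. The strategy rests on ring B: C8 carries the carboxyl carbon C17 and C9 carries C11, which can be raised to aldehyde level, so C17–C8–C9–C11 is a 1,4-dicarbonyl array whose central bond C8–C9 is a ring B bond. That bond is cut as an oxidative coupling of the C8=C17 ketene acetal with the C9=C11 enol ether in the ring A compound 17.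
4. 17 goes back to (S)-2-allyl-2,6,6-trimethylcyclohexanone 5 (C10 by enantioselective decarboxylative allylation; C6 by epoxide homologation; C7, C8 and C17 by a homoenolate; C11 by ozonolysis).
5. Ring order: ring A is bought (1); ring B is the only ring made (step 10).

Key step: step 10

Remark: carbons are numbered as in the labdane skeleton; C5 is not controlled before ring B is closed, so 6 to 19 are carried as C5 epimer pairs (SMILES left open at that centre, as at the transient centres of 6 and 11) and C5 is settled in step 12; the (S)-ligand is assumed to give the same sense of induction as with simpler 2-alkylcyclohexanone enol carbonates.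

**Route**

Step 1
Reactants: 1 2,2,6-trimethylcyclohexanone; 2 allyl chloroformate
Product: 4 allyl 2,6,6-trimethylcyclohex-1-en-1-yl carbonate, via lithium enolate 3 (not isolated)
Conditions: LiHMDS, THF, 0 °C; then 2, −78 → 0 °C
Reagents that add atoms: none
Why: The ketone has a single enolizable α-carbon, so LiHMDS gives one tetrasubstituted enolate, and the hard chloroformate acylates this hindered enolate on oxygen (enol carbonate formation).

Step 2
Reactants: 4 allyl 2,6,6-trimethylcyclohex-1-en-1-yl carbonate
Product: 5 (S)-2-allyl-2,6,6-trimethylcyclohexan-1-one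
Conditions: Pd2(dba)3 (2.5 mol%), (S)-t-BuPHOX (6 mol%), THF, 25 °C
Reagents that add atoms: none
Why: Enantioselective decarboxylative allylic alkylation (Tsuji–Trost type): zerovalent palladium ionizes the allyl carbonate, CO2 is lost and the enolate recombines with the π-allyl unit inside the chiral phosphinooxazoline pocket, which sets the quaternary C10 as (S) in the sense established for 2-alkylcyclohexanone enol carbonates with the (S)-ligand.

Step 3
Reactants: 5 (S)-2-allyl-2,6,6-trimethylcyclohexan-1-one
Product: 6 (4S)-4-allyl-4,8,8-trimethyl-1-oxaspiro[2.5]octane (both configurations at the spiro carbon)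
Conditions: Me3S+ I−, n-BuLi, THF, −10 °C; then 5, −10 → 25 °C
Reagents that add atoms: trimethylsulfonium iodide, C[S+](C)C.[I-]
Why: Corey–Chaykovsky epoxidation: the ketone cannot enolize, so the small unstabilized sulfur ylide can only add to the carbonyl and close to the epoxide; the configuration of the spiro carbon is not controlled and is lost in step 4.

Step 4
Reactants: 6 (4S)-4-allyl-4,8,8-trimethyl-1-oxaspiro[2.5]octane
Product: 7 (2S)-2-allyl-2,6,6-trimethylcyclohexane-1-carbaldehyde (both C5 epimers)
Conditions: BF3·OEt2 (0.2 equiv), CH2Cl2, −78 °C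
Reagents that add atoms: none
Why: Meinwald rearrangement: the Lewis acid opens the epoxide at the tertiary carbon C5 and a 1,2-hydride shift from the CH2O carbon gives the C6 aldehyde; C5 is formed as both epimers, which is accepted because this centre is settled later next to the C6 ketone (step 12).

Step 5
Reactants: 7 (2S)-2-allyl-2,6,6-trimethylcyclohexane-1-carbaldehyde; 8 tert-butyl 3-bromopropanoate
Product: 11 tert-butyl 4-[(2S)-2-allyl-2,6,6-trimethylcyclohexyl]-4-hydroxybutanoate (mixture at C5 and C6), via organozinc bromide 9 (not isolated), via titanium homoenolate 10 (not isolated)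
Conditions: 8, Zn, LiCl, THF, 40 °C; ClTi(OiPr)3, CH2Cl2/THF, −30 °C; then 7, −30 → 0 °C; aq. NH4Cl
Reagents that add atoms: none
Why: Homoenolate addition: zinc insertion into the bromide followed by transmetalation to titanium gives an ester-tolerant nucleophile that is Lewis acidic enough to add to the hindered aldehyde but not to esters, and the tert-butyl ester slows lactonization of the γ-alkoxide; the new carbinol centre C6 is irrelevant because it is oxidized next.

Step 6
Reactants: 11 tert-butyl 4-[(2S)-2-allyl-2,6,6-trimethylcyclohexyl]-4-hydroxybutanoate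
Product: 12 tert-butyl 4-[(2S)-2-allyl-2,6,6-trimethylcyclohexyl]-4-oxobutanoate (both C5 epimers)
Conditions: Dess–Martin periodinane, CH2Cl2, 25 °C
Reagents that add atoms: none
Why: Dess–Martin oxidation turns the secondary alcohol into the ketone under neutral conditions that leave the alkene and the tert-butyl ester untouched.

Step 7
Reactants: 12 tert-butyl 4-[(2S)-2-allyl-2,6,6-trimethylcyclohexyl]-4-oxobutanoate
Product: 13 tert-butyl 3-{2-[(2S)-2-allyl-2,6,6-trimethylcyclohexyl]-1,3-dioxolan-2-yl}propanoate (both C5 epimers)
Conditions: TMSOCH2CH2OTMS, TMSOTf (5 mol%), CH2Cl2, −78 → −20 °C; pyridine quench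
Reagents that add atoms: 1,2-bis(trimethylsilyloxy)ethane, C[Si](C)(C)OCCO[Si](C)(C)C
Why: Silyl triflate-catalysed ketalization with the bis-silyl ether of ethylene glycol is driven by formation of hexamethyldisiloxane and runs at low temperature, which suits a hindered ketone and spares the acid-labile tert-butyl ester.

Step 8
Reactants: 13 tert-butyl 3-{2-[(2S)-2-allyl-2,6,6-trimethylcyclohexyl]-1,3-dioxolan-2-yl}propanoate
Product: 15 tert-butyl 3-{2-[(2S)-2,6,6-trimethyl-2-(2-oxoethyl)cyclohexyl]-1,3-dioxolan-2-yl}propanoate (both C5 epimers), via secondary ozonide 14 (not isolated)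
Conditions: O3, CH2Cl2, −78 °C; then PPh3, −78 → 25 °C
Reagents that add atoms: ozone, O=[O+][O-]
Why: Ozonolysis with reductive work-up cleaves the only alkene to the C11 aldehyde; ketal and ester are inert to ozone at −78 °C.

Step 9
Reactants: 15 tert-butyl 3-{2-[(2S)-2,6,6-trimethyl-2-(2-oxoethyl)cyclohexyl]-1,3-dioxolan-2-yl}propanoate
Product: 17 ring A bis-enol derivative (C8=C17 tert-butyl TBS ketene acetal; C6 dioxolane; C9=C11 TBS enol ether on the quaternary C10; both C5 epimers; alkene geometries not controlled), via dipotassium bis-enolate 16 (not isolated)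
Conditions: KHMDS (2.4 equiv), THF, −78 °C; TBSCl (2.6 equiv), −78 → 0 °C; pentane, filtration, no aqueous work-up
Reagents that add atoms: tert-butyldimethylsilyl chloride, CC(C)(C)[Si](C)(C)Cl
Why: Enolate O-silylation: the first equivalent of base removes the more acidic aldehyde α-hydrogen at C9 (the only enolizable side, C10 being quaternary), the second the ester α-hydrogen at C8, and the two potassium enolates are silylated on oxygen to the enol ether and the ketene acetal; the C6 ketal blocks the ketone from enolization.

Step 10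
Reactants: 17 ring A bis-enol derivative
Product: 18 decalin with C6 dioxolane, C17 tert-butyl ester on C8 and C11 dimethyl acetal on C9 (ester anti to the 10-methyl; C5 epimers)
Conditions: reticulated vitreous carbon anode, Pt cathode, undivided cell, LiClO4 (0.1 M), 2,6-lutidine, MeOH/CH2Cl2 (1:4), −78 °C, constant current, 2.2 F/mol
Reagents that add atoms: methanol, CO
Why: Proposed new method: one-electron oxidation at the anode of the silyl ketene acetal, the most easily oxidized group, gives a radical cation whose C8 adds to C9, the nucleophilic carbon of the tethered silyl enol ether; the C11 α-silyloxy radical is oxidized a second time and taken up by methanol as the dimethyl acetal, while C17 loses silicon to methanol and returns the tert-butyl ester. The closest known reaction types are the intramolecular anodic coupling of enol ethers with other electron-rich alkenes and the oxidative coupling of bis-silyl enol ethers to 1,4-dicarbonyl compounds; a ketene acetal and aldehyde enol ether pair closing a cyclohexane is the extension. Ring B closes in a 6-exo-trig mode, C11 staying outside the ring. C8 is controlled by a chair-like transition state that keeps the ester equatorial and away from the axial C10 methyl; C9 is expected to place C11 equatorial in the same chair but is not relied on, since it is re-equilibrated as the aldehyde in step 12. The step needs chemoselective oxidation of the ketene acetal (secured by its lower oxidation potential; ketal, ester and lutidine are inert at that potential) and ring closure faster than methanol capture or methanolysis, which the low methanol content, the low temperature and the fully substituted C10 and C6 in the tether favour. Any free aldehyde or mixed methyl silyl acetal formed beside 18 converges with it in step 11.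

Step 11
Reactants: 18 decalin with C6 dioxolane, C17 tert-butyl ester and C11 dimethyl acetal
Product: 19 tert-butyl 1-formyl-5,5,8a-trimethyl-4-oxodecahydronaphthalene-2-carboxylate (labdane C6 ketone and C11 aldehyde; C5 epimers)
Conditions: 1 M HCl (aq), THF, 25 °C
Reagents that add atoms: water, O
Why: Acid-catalysed acetal hydrolysis frees the C11 aldehyde and the C6 ketone (the crowded ketal ionizes readily), while the tert-butyl ester survives dilute aqueous acid at room temperature.

Step 12
Reactants: 19 keto aldehyde (C5 epimers)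
Product: 20 tert-butyl 1-formyl-5,5,8a-trimethyl-4-oxodecahydronaphthalene-2-carboxylate as the single trans-fused isomer (5-H anti to the 10-methyl; 8-ester and 9-formyl equatorial and trans; 9-H syn to 5-H)
Conditions: NaOMe (0.2 equiv), MeOH, 25 → 40 °C
Reagents that add atoms: none
Why: Base-mediated epimerization through the C6 ketone enolate (C5) and the C11 aldehyde enolate (C9): with the C8 ester fixed equatorial, the trans-fused chair–chair decalin with equatorial formyl should be the most stable arrangement (a cis fusion would force the quaternary C4 axial on ring B), protonation of the C9 enolate also occurs kinetically on the face away from the axial C10 methyl, and catalytic methoxide does not enolize the ester centre C8.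

Step 13
Reactants: 20 trans-fused keto aldehyde
Product: 21 tert-butyl 5,5,8a-trimethyl-4-oxo-1-vinyldecahydronaphthalene-2-carboxylate (stereocentres as in 20)
Conditions: Ph3PCH3Br, KHMDS, THF, 0 °C; then 20, −78 → 0 °C
Reagents that add atoms: methyltriphenylphosphonium bromide, C[P+](c1ccccc1)(c1ccccc1)c1ccccc1.[Br-]
Why: Wittig methylenation is selective for the aldehyde because the C6 ketone, flanked by C5 and its two quaternary neighbours, does not react with the ylide at low temperature.

Step 14
Reactants: 21 vinyl keto ester
Product: 23 tert-butyl 5,5,8a-trimethyl-4-(trifluoromethylsulfonyloxy)-1-vinyl-1,2,4a,5,6,7,8,8a-octahydronaphthalene-2-carboxylate (C6–C7 enol triflate), via potassium enolate 22 (not isolated)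
Conditions: KHMDS (1.05 equiv), THF, −78 °C; PhNTf2, −78 → 0 °C
Reagents that add atoms: N-phenylbis(trifluoromethanesulfonimide), O=S(=O)(N(c1ccccc1)S(=O)(=O)C(F)(F)F)C(F)(F)F
Why: Kinetic deprotonation of the ketone occurs at the C7 methylene rather than at the shielded C5 methine, and the ketone is more acidic than the ester, so O-triflation of the enolate with the triflimide gives the C6–C7 enol triflate.

Step 15
Reactants: 23 enol triflate
Product: 24 tert-butyl 5,5,8a-trimethyl-1-vinyl-1,2,4a,5,6,7,8,8a-octahydronaphthalene-2-carboxylate (C6=C7 alkene; stereocentres as in 20)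
Conditions: Pd(OAc)2 (5 mol%), PPh3 (10 mol%), HCO2H, Bu3N, DMF, 60 °C
Reagents that add atoms: none
Why: Palladium-catalysed formate reduction of an enol triflate (oxidative addition, formate-to-hydride exchange with loss of CO2, reductive elimination) replaces OTf by H and so fixes the C6=C7 alkene; the amine is too weak a base to move the double bond into conjugation with the ester.

Step 16
Reactants: 25 2-(prop-2-yn-1-yloxy)tetrahydro-2H-pyran
Product: 27 tert-butyl 4-(tetrahydro-2H-pyran-2-yloxy)but-2-ynoate, via lithium acetylide 26 (not isolated)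
Conditions: n-BuLi, THF, −78 °C; Boc2O, −78 → 0 °C
Reagents that add atoms: di-tert-butyl dicarbonate, CC(C)(C)OC(=O)OC(=O)OC(C)(C)C
Why: Acylation of a lithium acetylide with Boc2O gives the tert-butyl ynoate; the THP ether tolerates the base.

Step 17
Reactants: 27 tert-butyl 4-(tetrahydro-2H-pyran-2-yloxy)but-2-ynoate
Product: 28 tert-butyl 4-hydroxybut-2-ynoate
Conditions: PPTS (cat.), MeOH, 40 °C
Reagents that add atoms: none
Why: Acid-catalysed transacetalization to methanol removes the THP group without touching the tert-butyl ester or the alkyne.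

Step 18
Reactants: 28 tert-butyl 4-hydroxybut-2-ynoate
Product: 29 tert-butyl 4-acetoxybut-2-ynoate
Conditions: Ac2O, pyridine, DMAP (cat.), CH2Cl2, 0 → 25 °C
Reagents that add atoms: acetic anhydride, CC(=O)OC(C)=O
Why: Nucleophilic catalysis by DMAP acetylates the primary alcohol.

Step 19
Reactants: 29 tert-butyl 4-acetoxybut-2-ynoate
Product: 30 tert-butyl (Z)-4-acetoxy-3-iodobut-2-enoate (iodine cis to the ester)
Conditions: NaI, AcOH, 70 °C
Reagents that add atoms: sodium iodide, [Na+].[I-]
Why: Conjugate hydroiodination of the ynoate: iodide adds to C3 and the allenolate is protonated anti, which gives the (Z)-3-iodoenoate with iodine cis to the ester.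

Step 20
Reactants: 24 9-vinyl decalin ester; 30 tert-butyl (Z)-4-acetoxy-3-iodobut-2-enoate
Product: 32 di-tert-butyl ester of the target (C15 and C17 tert-butyl esters; C16 acetate; 13E), via B-alkyl-9-BBN 31 (not isolated)
Conditions: 9-BBN, THF, 0 → 25 °C; then 30, PdCl2(dppf) (5 mol%), AsPh3, K3PO4 (3 M aq), DMF, 25 °C
Reagents that add atoms: none
Why: 9-BBN adds anti-Markovnikov to the terminal vinyl group (the ring alkene is disubstituted and shielded), and the B-alkyl Suzuki–Miyaura coupling then joins C12 to C13 with retention of the iodoalkene geometry, so that the chain is cis to the ester and the 13E alkene results.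

Step 21
Reactants: 32 di-tert-butyl ester of the target
Product: 33 CNP0108723.1 (target diacid)
Conditions: TFA, CH2Cl2, 0 → 25 °C
Reagents that add atoms: none
Why: Acidolysis cleaves both tert-butyl esters by loss of 2-methylpropene while the primary acetate, the two alkenes and the stereocentres are not affected.

**Compound list**

1 | 2,2,6-trimethylcyclohexanone | CC1CCCC(C)(C)C1=O | starting material
2 | allyl chloroformate | C=CCOC(Cl)=O | starting material
3 | lithium 2,6,6-trimethylcyclohex-1-en-1-olate | CC1=C([O-])C(C)(C)CCC1.[Li+] | intermediate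
4 | allyl 2,6,6-trimethylcyclohex-1-en-1-yl carbonate | C=CCOC(=O)OC1=C(C)CCCC1(C)C | intermediate
5 | (S)-2-allyl-2,6,6-trimethylcyclohexan-1-one | C=CC[C@]1(C)CCCC(C)(C)C1=O | intermediate
6 | (4S)-4-allyl-4,8,8-trimethyl-1-oxaspiro[2.5]octane, both configurations at the spiro carbon | C=CC[C@]1(C)CCCC(C)(C)C12CO2 | intermediate
7 | (2S)-2-allyl-2,6,6-trimethylcyclohexane-1-carbaldehyde, both C5 epimers | C=CC[C@]1(C)CCCC(C)(C)C1C=O | intermediate
8 | tert-butyl 3-bromopropanoate | CC(C)(C)OC(=O)CCBr | starting material
9 | (3-tert-butoxy-3-oxopropyl)zinc bromide | CC(C)(C)OC(=O)CC[Zn]Br | intermediate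
10 | (3-tert-butoxy-3-oxopropyl)triisopropoxytitanium | CC(C)O[Ti](OC(C)C)(OC(C)C)CCC(=O)OC(C)(C)C | intermediate
11 | tert-butyl 4-[(2S)-2-allyl-2,6,6-trimethylcyclohexyl]-4-hydroxybutanoate, mixture at C5 and C6 | C=CC[C@]1(C)CCCC(C)(C)C1C(O)CCC(=O)OC(C)(C)C | intermediate
12 | tert-butyl 4-[(2S)-2-allyl-2,6,6-trimethylcyclohexyl]-4-oxobutanoate, both C5 epimers | C=CC[C@]1(C)CCCC(C)(C)C1C(=O)CCC(=O)OC(C)(C)C | intermediate
13 | tert-butyl 3-{2-[(2S)-2-allyl-2,6,6-trimethylcyclohexyl]-1,3-dioxolan-2-yl}propanoate, both C5 epimers | C=CC[C@]1(C)CCCC(C)(C)C1C1(CCC(=O)OC(C)(C)C)OCCO1 | intermediate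
14 | secondary ozonide (1,2,4-trioxolane) of 13 | CC(C)(C)OC(=O)CCC1(OCCO1)C1C(C)(C)CCC[C@@]1(C)CC1OCOO1 | intermediate
15 | tert-butyl 3-{2-[(2S)-2,6,6-trimethyl-2-(2-oxoethyl)cyclohexyl]-1,3-dioxolan-2-yl}propanoate, both C5 epimers | O=CC[C@]1(C)CCCC(C)(C)C1C1(CCC(=O)OC(C)(C)C)OCCO1 | intermediate
16 | dipotassium bis-enolate of 15 (C9=C11 aldehyde enolate, C8=C17 ester enolate) | [K+].[K+].[O-]C=C[C@]1(C)CCCC(C)(C)C1C1(CC=C([O-])OC(C)(C)C)OCCO1 | intermediate
17 | ring A bis-enol derivative: C8=C17 tert-butyl TBS ketene acetal, C6 dioxolane, C9=C11 TBS enol ether, both C5 epimers | CC(C)(C)OC(O[Si](C)(C)C(C)(C)C)=CCC1(OCCO1)C1C(C)(C)CCC[C@@]1(C)C=CO[Si](C)(C)C(C)(C)C | intermediate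
18 | tert-butyl 1'-(dimethoxymethyl)-5',5',8a'-trimethyloctahydrospiro[1,3-dioxolane-2,4'-naphthalene]-2'-carboxylate (C6 dioxolane, C17 ester, C11 acetal; ester anti to 10-methyl; C5 epimers) | COC(OC)[C@@H]1[C@@H](C(=O)OC(C)(C)C)CC2(OCCO2)C2C(C)(C)CCC[C@@]12C | intermediate
19 | tert-butyl 1-formyl-5,5,8a-trimethyl-4-oxodecahydronaphthalene-2-carboxylate, C5 epimers | O=C[C@@H]1[C@@H](C(=O)OC(C)(C)C)CC(=O)C2C(C)(C)CCC[C@@]12C | intermediate
20 | tert-butyl 1-formyl-5,5,8a-trimethyl-4-oxodecahydronaphthalene-2-carboxylate, trans-fused, ester and formyl equatorial and trans | O=C[C@@H]1[C@@H](C(=O)OC(C)(C)C)CC(=O)[C@@H]2C(C)(C)CCC[C@@]12C | intermediate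
21 | tert-butyl 5,5,8a-trimethyl-4-oxo-1-vinyldecahydronaphthalene-2-carboxylate, stereocentres as in 20 | C=C[C@@H]1[C@@H](C(=O)OC(C)(C)C)CC(=O)[C@@H]2C(C)(C)CCC[C@@]12C | intermediate
22 | potassium C6–C7 enolate of 21 | [K+].C=C[C@@H]1[C@@H](C(=O)OC(C)(C)C)C=C([O-])[C@@H]2C(C)(C)CCC[C@@]12C | intermediate
23 | C6–C7 enol triflate of 21 | C=C[C@@H]1[C@@H](C(=O)OC(C)(C)C)C=C(OS(=O)(=O)C(F)(F)F)[C@@H]2C(C)(C)CCC[C@@]12C | intermediate
24 | tert-butyl 5,5,8a-trimethyl-1-vinyl-1,2,4a,5,6,7,8,8a-octahydronaphthalene-2-carboxylate, stereocentres as in 20 | C=C[C@@H]1[C@@H](C(=O)OC(C)(C)C)C=C[C@@H]2C(C)(C)CCC[C@@]12C | intermediate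
25 | 2-(prop-2-yn-1-yloxy)tetrahydro-2H-pyran | C#CCOC1CCCCO1 | starting material
26 | lithium acetylide of 25 | [Li+].[C-]#CCOC1CCCCO1 | intermediate
27 | tert-butyl 4-(tetrahydro-2H-pyran-2-yloxy)but-2-ynoate | CC(C)(C)OC(=O)C#CCOC1CCCCO1 | intermediate
28 | tert-butyl 4-hydroxybut-2-ynoate | CC(C)(C)OC(=O)C#CCO | intermediate
29 | tert-butyl 4-acetoxybut-2-ynoate | CC(=O)OCC#CC(=O)OC(C)(C)C | intermediate
30 | tert-butyl (Z)-4-acetoxy-3-iodobut-2-enoate | CC(=O)OC/C(I)=C/C(=O)OC(C)(C)C | intermediate
31 | B-alkyl-9-BBN from 24 (boron on C12) | C1CC2CCCC(C1)B2CC[C@@H]1[C@@H](C(=O)OC(C)(C)C)C=C[C@@H]2C(C)(C)CCC[C@@]12C | intermediate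
32 | di-tert-butyl ester of the target (13E) | CC(=O)OC/C(=C/C(=O)OC(C)(C)C)CC[C@@H]1[C@@H](C(=O)OC(C)(C)C)C=C[C@@H]2C(C)(C)CCC[C@@]12C | intermediate
33 | CNP0108723.1 | CC(=O)OC/C(=C/C(=O)O)CC[C@@H]1[C@@H](C(=O)O)C=C[C@@H]2C(C)(C)CCC[C@@]12C | target

**Step count**

Total: 21 steps. Longest linear sequence: 17 steps (steps 1 to 15, 20 and 21); steps 16 to 19 make the side-chain piece 30.

**Steps most likely to fail**

Step 10. The ketene acetal may be methanolysed before it is oxidized, the radical cation may be captured by methanol before it reaches C9, or closure may be slowed by the crowding that the C6 ketal brings next to the C4 and C10 methyls. The fallback uses known radical chemistry and sets out from 17. One equivalent of NBS in THF at −78 °C should brominate only the far more nucleophilic ketene acetal and give tert-butyl 2-bromo-3-{2-[2,6,6-trimethyl-2-(2-silyloxyvinyl)cyclohexyl]-1,3-dioxolan-2-yl}propanoate F1 with the enol ether intact. Bu3SnH and AIBN in benzene at 80 °C should then close ring B by 6-exo-trig addition of the α-ester radical to C9 of the enol ether, with hydrogen transfer to C11, to give the C11 silyl ether decalin F2. Aqueous HCl in THF removes the ketal and the silyl group to give the hydroxy ketone F3, and Dess–Martin oxidation returns the route to 19 before step 12.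

Step 7. The ketone, attached to a methine between two quaternary carbons, may not ketalize, or forcing it may cost the tert-butyl ester. The fallback carries C6 as a protected carbinol and sets out from 11. TESCl and imidazole give the triethylsilyl ether F4 (both C6 epimers). Ozonolysis as in step 8 gives the aldehyde F5, and double silylation as in step 9 gives the bis-enol derivative F6. Electrolysis as in step 10 gives the decalin F7 with a C6 silyloxy group. Aqueous HCl in THF cleaves the acetal and the triethylsilyl ether to the hydroxy aldehyde F8, and Dess–Martin oxidation of the C6 carbinol rejoins the route at 19.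

Step 3. The ylide may fail to add to a carbonyl flanked by two quaternary carbons and decompose instead, returning 5. The fallback sets out from 5 and uses a silicon-based one-carbon homologation. Methoxy(trimethylsilyl)methyllithium (from (methoxymethyl)trimethylsilane and s-BuLi, THF, −78 → −25 °C) adds to the ketone to give the β-hydroxysilane F9. Formic acid then effects Peterson elimination to the methyl enol ether and its hydrolysis, which gives the aldehyde 7.

Further compounds
F1 | step 10 | tert-butyl 2-bromo-3-{2-[2,6,6-trimethyl-2-(2-(tert-butyldimethylsilyloxy)vinyl)cyclohexyl]-1,3-dioxolan-2-yl}propanoate | CC(C)(C)OC(=O)C(Br)CC1(OCCO1)C1C(C)(C)CCC[C@@]1(C)C=CO[Si](C)(C)C(C)(C)C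
F2 | step 10 | decalin with C6 dioxolane, C17 tert-butyl ester and C11 tert-butyldimethylsilyl ether | CC(C)(C)[Si](C)(C)OC[C@@H]1[C@@H](C(=O)OC(C)(C)C)CC2(OCCO2)C2C(C)(C)CCC[C@@]12C
F3 | step 10 | tert-butyl 1-(hydroxymethyl)-5,5,8a-trimethyl-4-oxodecahydronaphthalene-2-carboxylate | OC[C@@H]1[C@@H](C(=O)OC(C)(C)C)CC(=O)C2C(C)(C)CCC[C@@]12C
F4 | step 7 | tert-butyl 4-[(2S)-2-allyl-2,6,6-trimethylcyclohexyl]-4-(triethylsilyloxy)butanoate | C=CC[C@]1(C)CCCC(C)(C)C1C(CCC(=O)OC(C)(C)C)O[Si](CC)(CC)CC
F5 | step 7 | tert-butyl 4-[(2S)-2,6,6-trimethyl-2-(2-oxoethyl)cyclohexyl]-4-(triethylsilyloxy)butanoate | O=CC[C@]1(C)CCCC(C)(C)C1C(CCC(=O)OC(C)(C)C)O[Si](CC)(CC)CC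
F6 | step 7 | ring A bis-enol derivative with C6 triethylsilyloxy group (C8=C17 TBS ketene acetal, C9=C11 TBS enol ether) | CC(C)(C)OC(O[Si](C)(C)C(C)(C)C)=CCC(O[Si](CC)(CC)CC)C1C(C)(C)CCC[C@@]1(C)C=CO[Si](C)(C)C(C)(C)C
F7 | step 7 | decalin with C6 triethylsilyloxy group, C17 tert-butyl ester and C11 dimethyl acetal | COC(OC)[C@@H]1[C@@H](C(=O)OC(C)(C)C)CC(O[Si](CC)(CC)CC)C2C(C)(C)CCC[C@@]12C
F8 | step 7 | tert-butyl 1-formyl-4-hydroxy-5,5,8a-trimethyldecahydronaphthalene-2-carboxylate | O=C[C@@H]1[C@@H](C(=O)OC(C)(C)C)CC(O)C2C(C)(C)CCC[C@@]12C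
F9 | step 3 | (2S)-2-allyl-1-[methoxy(trimethylsilyl)methyl]-2,6,6-trimethylcyclohexan-1-ol | C=CC[C@]1(C)CCCC(C)(C)C1(O)C(OC)[Si](C)(C)C
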